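## Retrosynthetic overview

- Target: 3-hexadecyl-2-hydroxy-5-methoxy-1,4-benzoquinone, one ring, no stereocentre. Ring numbering used throughout: C1 and C4 are the carbonyl carbons, C2 carries OH, C3 the hexadecyl chain, C5 OMe, C6 H.
- Feature the route rests on: the para pair C1/C4, flanked by C2–O and C3–alkyl on one side and by C5–OMe and C6–H on the other, is the substitution pattern of a Dötz 4-methoxyphenol. The quinone is therefore traced back to a 4-methoxyphenol that carries a silyl ether on O2.
- Key disconnection (the only ring, closed in one step): bonds C3–C4, C1–C2 and C1–C6. The pieces are a chromium methoxy(1-methoxyvinyl)carbene (C4, C5, C6 and both methyl ethers), one carbonyl ligand (C1) and a hexadecyl siloxyalkyne (C2, C3).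
- Carbene complex from methyl vinyl ether and Cr(CO)6; siloxyalkyne from ethyl heptadecanoate by Kowalski ynolate formation and O-silylation.
- After ring formation: oxidative demethylation at C4 to the quinone, then removal of the silyl group.

Key step: step 3

Remark: the target is taken as the 2-hydroxy-1,4-quinone tautomer written in its SMILES; in the SMILES of chromium compounds the carbonyl ligands are written Cr=C=O, and the π-bound arene of 10 is written as a separate part.

## Route

Step 1
Reactants: 1 methyl vinyl ether; 2 chromium hexacarbonyl, Cr(CO)6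
Product: 5 pentacarbonyl[methoxy(1-methoxyvinyl)carbene]chromium, via 1-methoxyvinyllithium 3 (not isolated), via lithium acylchromate 4 (not isolated)
Conditions: t-BuLi, THF, −78 → 0 °C; then 2, Et2O, 0 → 25 °C; solvent exchange, MeOTf, CH2Cl2, 0 → 25 °C
Reagents that add atoms: methyl trifluoromethanesulfonate, COS(=O)(=O)C(F)(F)F
Why: This is the standard Fischer carbene complex synthesis (α-lithiation of the vinyl ether, addition of the vinyllithium to a carbonyl ligand of Cr(CO)6, O-methylation of the acylchromate by a hard methylating agent), and the α-methoxy group, like the α-methyl group of the well-behaved isopropenyl analogue, should keep the vinyl unit from polymerising.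

Step 2
Reactants: 6 ethyl heptadecanoate
Product: 9 1-(triisopropylsilyloxy)octadec-1-yne, via lithium dibromoenolate 7 (not isolated), via lithium ynolate 8 (not isolated)
Conditions: CH2Br2, lithium 2,2,6,6-tetramethylpiperidide, THF, −78 °C; LiN(SiMe3)2, −78 → −20 °C; n-BuLi, −78 → 25 °C; i-Pr3SiCl, −78 → 0 °C
Reagents that add atoms: dibromomethane, BrCBr; chlorotriisopropylsilane, CC(C)[Si](Cl)(C(C)C)C(C)C
Why: Kowalski ester homologation: dibromomethyllithium is acylated by the ester, the dibromoketone is held as enolate 7, bromine–lithium exchange triggers a 1,2-shift of the hexadecyl group with loss of bromide to ynolate 8, and the bulky silyl chloride silylates oxygen in preference to carbon.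

Step 3
Reactants: 5 pentacarbonyl[methoxy(1-methoxyvinyl)carbene]chromium; 9 1-(triisopropylsilyloxy)octadec-1-yne
Product: 11 3-hexadecyl-4,5-dimethoxy-2-(triisopropylsilyloxy)phenol, via tricarbonylchromium arene complex 10 (not isolated)
Conditions: degassed THF, 50 °C, Ar; then air, Et2O, 25 °C; neutral work-up
Reagents that add atoms: none
Why: Proposed new method: heating frees one coordination site on chromium, the ynol ether 9 binds and inserts into the Cr=C bond with its electron-rich, chain-bearing carbon attacking the electrophilic carbene carbon (C3–C4), so that the siloxy-bearing carbon becomes a new carbene centre; this takes up a carbonyl ligand (C1–C2) to give a chromium-bound dienylketene. The only ring is then closed by a 6π-electrocyclisation in which the ketene carbon bonds to the terminal CH2 of the former methoxyvinyl group (C1–C6), and enolisation of the cyclohexadienone gives the chromium-bound phenol 10, from which air releases 11. The closest known reaction type is the Dötz benzannulation of alkenyl(methoxy)carbene chromium complexes with alkyl- and silyl-substituted alkynes, a siloxyalkyne being untested as the alkyne component. No stereocentre is formed. The step needs a single orientation of alkyne insertion, and two things in 9 work for it: the polarisation of the ynol ether, which parallels the known insertions of ynamines and alkoxyalkynes that place the heteroatom on the new carbene carbon, and the bulk of the triisopropylsilyloxy group, which prefers the metal-bound position that the larger alkyne substituent normally takes. If the donor-stabilised siloxycarbene is slow to carbonylate, irradiation under CO, as in the photochemical benzannulation of dienyl(alkoxy)carbene chromium complexes, should push it on to the same phenol.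

Step 4
Reactants: 11 3-hexadecyl-4,5-dimethoxy-2-(triisopropylsilyloxy)phenol
Product: 12 3-hexadecyl-5-methoxy-2-(triisopropylsilyloxy)cyclohexa-2,5-diene-1,4-dione
Conditions: (NH4)2Ce(NO3)6, MeCN/H2O, 0 °C, short reaction time
Reagents that add atoms: water, O
Why: Oxidative demethylation of a para-methoxyphenol by (NH4)2Ce(NO3)6: two-electron oxidation gives the C4 oxocarbenium ion, water adds at C4 and methanol leaves, so the C4 methyl ether is consumed while the C5 methyl ether, the silyl ether on O2 and the saturated chain should survive the brief, cold, weakly acidic conditions.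

Step 5
Reactants: 12 3-hexadecyl-5-methoxy-2-(triisopropylsilyloxy)cyclohexa-2,5-diene-1,4-dione
Product: 13 3-hexadecyl-2-hydroxy-5-methoxycyclohexa-2,5-diene-1,4-dione
Conditions: HF·pyridine, THF, 0 °C
Reagents that add atoms: none
Why: Fluoride-mediated desilylation: the silyloxyquinone is a vinylogous silyl ester and should be cleaved readily by buffered HF, which leaves the C5 vinylogous methyl ester and the quinone untouched and gives the hydroxyquinone in its stable 2-hydroxy-1,4-quinone tautomer.

## Compound list

1 | methyl vinyl ether | COC=C | starting material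
2 | chromium hexacarbonyl, Cr(CO)6 | O=C=[Cr](=C=O)(=C=O)(=C=O)(=C=O)=C=O | starting material
3 | 1-methoxyvinyllithium | [Li]C(=C)OC | intermediate
4 | lithium pentacarbonyl(2-methoxyacryloyl)chromate | [Li+].[O-]C(C(OC)=C)=[Cr](=C=O)(=C=O)(=C=O)(=C=O)=C=O | intermediate
5 | pentacarbonyl[methoxy(1-methoxyvinyl)carbene]chromium (zerovalent chromium) | COC(C(OC)=C)=[Cr](=C=O)(=C=O)(=C=O)(=C=O)=C=O | intermediate
6 | ethyl heptadecanoate | CCCCCCCCCCCCCCCCC(=O)OCC | starting material
7 | lithium 1,1-dibromooctadec-1-en-2-olate | [Li+].CCCCCCCCCCCCCCCCC([O-])=C(Br)Br | intermediate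
8 | lithium octadec-1-yn-1-olate | [Li+].CCCCCCCCCCCCCCCCC#C[O-] | intermediate
9 | 1-(triisopropylsilyloxy)octadec-1-yne | CCCCCCCCCCCCCCCCC#CO[Si](C(C)C)(C(C)C)C(C)C | intermediate
10 | tricarbonyl[η6-3-hexadecyl-4,5-dimethoxy-2-(triisopropylsilyloxy)phenol]chromium (π-complex) | CCCCCCCCCCCCCCCCc1c(O[Si](C(C)C)(C(C)C)C(C)C)c(O)cc(OC)c1OC.[Cr](=C=O)(=C=O)=C=O | intermediate
11 | 3-hexadecyl-4,5-dimethoxy-2-(triisopropylsilyloxy)phenol | CCCCCCCCCCCCCCCCc1c(O[Si](C(C)C)(C(C)C)C(C)C)c(O)cc(OC)c1OC | intermediate
12 | 3-hexadecyl-5-methoxy-2-(triisopropylsilyloxy)cyclohexa-2,5-diene-1,4-dione | CCCCCCCCCCCCCCCCC1=C(O[Si](C(C)C)(C(C)C)C(C)C)C(=O)C=C(OC)C1=O | intermediate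
13 | 3-hexadecyl-2-hydroxy-5-methoxycyclohexa-2,5-diene-1,4-dione (3-hexadecyl-2-hydroxy-5-methoxy-1,4-benzoquinone) | CCCCCCCCCCCCCCCCC1=C(O)C(=O)C=C(OC)C1=O | target

## Step count and risks

Total step count: 5. Longest linear sequence: 4 steps (step 1 or step 2, then steps 3, 4 and 5).

Steps most likely to fail:

1. Step 3 (the key step). The alkyne may insert but the donor-stabilised siloxycarbene may then fail to take up CO, so that the sequence stops before ring closure. The electron-rich alkyne may also insert in the opposite sense or add to the vinyl terminus of 5. The fallback uses known chemistry, with boron as the placeholder for the C2 oxygen, and sets out from 5.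
   - Commercial octadec-1-yne F1 is lithiated (n-BuLi, THF, −78 °C) and borylated with 2-isopropoxy-4,4,5,5-tetramethyl-1,3,2-dioxaborolane to 4,4,5,5-tetramethyl-2-(octadec-1-yn-1-yl)-1,3,2-dioxaborolane F2.
   - Dötz benzannulation of 5 with F2 (THF, 50 °C; air) is a known reaction of alkynylboronates, in which the boryl group takes the position next to the CO-derived carbon. It should give 3-hexadecyl-4,5-dimethoxy-2-(4,4,5,5-tetramethyl-1,3,2-dioxaborolan-2-yl)phenol F3.
   - Oxidation with (NH4)2Ce(NO3)6 in MeCN/H2O should give the quinone boronate 3-hexadecyl-5-methoxy-2-(4,4,5,5-tetramethyl-1,3,2-dioxaborolan-2-yl)cyclohexa-2,5-diene-1,4-dione F4.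
   - Oxidation of the C–B bond with Me3NO (CH2Cl2, 25 °C; aqueous work-up) should deliver the C2 hydroxyl. The fallback comes back to the route at 13.

2. Step 1. O-Methylation of the lithium acylchromate may be slow or incomplete, and the electron-rich alkenylcarbene complex may be lost by polymerisation while the alkylation drags on. The fallback sets out from 4 and replaces direct alkylation by the acyloxycarbene route.
   - Cation exchange with Me4NBr in water gives the isolable salt tetramethylammonium pentacarbonyl(2-methoxyacryloyl)chromate F5.
   - Acetyl bromide in CH2Cl2 at −40 °C converts it into pentacarbonyl[acetoxy(1-methoxyvinyl)carbene]chromium F6.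
   - Methanol added at low temperature exchanges the acetoxy group for methoxy. The fallback comes back to the route at 5.

3. Step 4. Water may attack the oxidised ring at C2 instead of C4, with loss of the silyl group and formation of an ortho-quinone. Alternatively the silyl group may migrate from O2 to O1 before oxidation; either process moves the carbonyl groups to the wrong carbons. The fallback sets out from 11 and separates oxidation from hydrolysis.
   - PhI(OAc)2 in anhydrous MeOH at 0 °C (oxidative dearomatisation of a para-methoxyphenol, with methanol as the only nucleophile) should give the quinone monoketal 3-hexadecyl-4,4,5-trimethoxy-2-(triisopropylsilyloxy)cyclohexa-2,5-dien-1-one F7.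
   - Mild aqueous acid (oxalic acid on wet silica, CH2Cl2) then hydrolyses the ketal. The fallback comes back to the route at 12.

## Further compounds

F1 | step 3 | octadec-1-yne | CCCCCCCCCCCCCCCCC#C
F2 | step 3 | 4,4,5,5-tetramethyl-2-(octadec-1-yn-1-yl)-1,3,2-dioxaborolane | CCCCCCCCCCCCCCCCC#CB1OC(C)(C)C(C)(C)O1
F3 | step 3 | 3-hexadecyl-4,5-dimethoxy-2-(4,4,5,5-tetramethyl-1,3,2-dioxaborolan-2-yl)phenol | CCCCCCCCCCCCCCCCc1c(B2OC(C)(C)C(C)(C)O2)c(O)cc(OC)c1OC
F4 | step 3 | 3-hexadecyl-5-methoxy-2-(4,4,5,5-tetramethyl-1,3,2-dioxaborolan-2-yl)cyclohexa-2,5-diene-1,4-dione | CCCCCCCCCCCCCCCCC1=C(B2OC(C)(C)C(C)(C)O2)C(=O)C=C(OC)C1=O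
F5 | step 1 | tetramethylammonium pentacarbonyl(2-methoxyacryloyl)chromate | C[N+](C)(C)C.[O-]C(C(OC)=C)=[Cr](=C=O)(=C=O)(=C=O)(=C=O)=C=O
F6 | step 1 | pentacarbonyl[acetoxy(1-methoxyvinyl)carbene]chromium | CC(=O)OC(C(OC)=C)=[Cr](=C=O)(=C=O)(=C=O)(=C=O)=C=O
F7 | step 4 | 3-hexadecyl-4,4,5-trimethoxy-2-(triisopropylsilyloxy)cyclohexa-2,5-dien-1-one | CCCCCCCCCCCCCCCCC1=C(O[Si](C(C)C)(C(C)C)C(C)C)C(=O)C=C(OC)C1(OC)OC
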